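## Retrosynthetic overview
1. Ambrein ⇒ Barton decarboxylation of an acid whose carboxyl carbon is a traceless linker ⇒ Ireland–Claisen [3,3] rearrangement of ester **11**. This step forms the C11–C12 bond and the E‑trisubstituted C13=C14 alkene in one operation.
2. Ester **11** comes from two pieces. One is a C8‑silyloxy homodrimanyl‑acetic acid (**10**), made from (+)-sclareolide, which already carries C5, C8, C9 and C10. The other is tertiary vinyl carbinol **7**, made from (S)‑dihydro‑γ‑ionone (**6**), which carries the monocycle stereocentre.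
3. Ketone **6** is prepared from a second portion of sclareolide‑derived diol by excising ring B (Hock/Criegee rearrangement, then alkoxy‑radical β‑scission with Cu‑mediated desaturation). Its C5 centre becomes the monocycle stereocentre.
4. No ring is constructed. Both carbocycles and all five stereocentres come from (+)-sclareolide.

Assumptions: the Claisen gives E:Z of about 3:1, and the isomers separate on AgNO3–silica. C9 migrates preferentially in the Hock rearrangement.

## Route

**Step 1**
Reactants: **1** (+)-sclareolide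
Product: **2** ambradiol
Conditions: LiAlH4, THF, 0 °C → 65 °C
Reagents that add atoms: none
Why: Lactone reduction (hydride addition) opens the lactone to the 8α,12‑diol without touching any stereocentre.

**Step 2**
Reactants: **2**
Product: **3** ambradiol 12‑pivalate
Conditions: PivCl, pyridine, DMAP (cat.), CH2Cl2, 0 °C
Reagents that add atoms: pivaloyl chloride, CC(C)(C)C(=O)Cl
Why: Selective acylation of the unhindered primary alcohol; the tertiary C8‑OH stays free.

**Step 3**
Reactants: **3**
Product: **4** 8‑hydroperoxide (C8 epimeric mixture)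
Conditions: 50 % aq. H2O2 (10 equiv), H2SO4 (cat.), CH2Cl2, 0 °C
Reagents that add atoms: hydrogen peroxide, OO
Why: SN1 substitution of the tertiary alcohol by H2O2 (via the C8 cation) gives the tertiary hydroperoxide; the C8 configuration is irrelevant because C8 is destroyed in the next step.

**Step 4**
Reactants: **4**
Product: **5** (3R)‑3‑hydroxy‑3‑[(1S,2S)‑1,3,3‑trimethyl‑2‑(3‑oxobutyl)cyclohexyl]propyl pivalate
Conditions: p‑TsOH·H2O (0.2 equiv), CH2Cl2, 0 °C → 25 °C
Reagents that add atoms: water, O (hydrolysis of the oxocarbenium; this oxygen becomes the ketone C=O)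
Why: Hock/Criegee rearrangement: the more substituted C9 migrates from C8 to oxygen with retention, so ring B opens to the C8 methyl ketone and a C9 secondary alcohol, while C5 and C10 are untouched.

**Step 5**
Reactants: **5**
Product: **6** (S)‑4‑(2,2‑dimethyl‑6‑methylenecyclohexyl)butan‑2‑one (dihydro‑γ‑ionone)
Conditions: Pb(OAc)4 (1.5 equiv), Cu(OAc)2 (0.2 equiv), toluene, 80 °C
Reagents that add atoms: none
Why: The C9 alkoxy radical undergoes β‑scission of the C9–C10 bond, releasing 3‑oxopropyl pivalate and a tertiary C10 radical. Cu(II) oxidises this radical by Hofmann‑type β‑H loss from the methyl group to give the exocyclic methylene. C5 is never involved, so its (S) configuration is retained.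

**Step 6**
Reactants: **6**
Product: **7** (3RS)‑5‑[(1S)‑2,2‑dimethyl‑6‑methylidenecyclohexyl]‑3‑methylpent‑1‑en‑3‑ol
Conditions: CH2=CHMgBr (1.5 equiv), THF, 0 °C → 25 °C
Reagents that add atoms: vinylmagnesium bromide, C=C[Mg]Br
Why: Grignard 1,2‑addition to the methyl ketone; the new carbinol centre is destroyed in Step 11, so its configuration is irrelevant.

**Step 7**
Reactants: **2**
Product: **8** ambradiol bis‑TBS ether
Conditions: TBSOTf (2.5 equiv), 2,6‑lutidine, CH2Cl2, 0 °C
Reagents that add atoms: tert‑butyldimethylsilyl triflate, CC(C)(C)[Si](C)(C)OS(=O)(=O)C(F)(F)F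
Why: Triflate silylation protects both the primary and the tertiary alcohol with no stereocentre involved.

**Step 8**
Reactants: **8**
Product: **9** 12‑ol, C8‑OTBS
Conditions: CSA (0.2 equiv), MeOH/CH2Cl2 (1:1), 0 °C
Reagents that add atoms: none
Why: Acid‑catalysed methanolysis cleaves the primary TBS ether much faster than the hindered tertiary one.

**Step 9**
Reactants: **9**
Product: **10** 2‑[(1R,2R,4aS,8aS)‑2‑(TBSO)‑2,5,5,8a‑tetramethyldecahydronaphthalen‑1‑yl]acetic acid
Conditions: TEMPO (0.2 equiv), NaClO2 (2.5 equiv), NaOCl (0.02 equiv), MeCN/pH 6.7 phosphate buffer, 35 °C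
Reagents that add atoms: sodium chlorite, [Na+].[O-]Cl=O
Why: TEMPO/chlorite oxidation takes the primary alcohol straight to the acid, and the C8 silyl ether prevents re‑lactonisation.

**Step 10**
Reactants: **10**, **7**
Product: **11** allylic ester
Conditions: (COCl)2, DMF (cat.), CH2Cl2, 0 °C → 25 °C; concentrate; then the lithium alkoxide of **7** (n‑BuLi, THF, −78 °C), THF, −78 → 0 °C
Reagents that add atoms: none
Why: The acid chloride acylates the lithium alkoxide of the tertiary allylic alcohol, giving the Claisen substrate (C14 epimers converge in Step 11).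

**Step 11**
Reactants: **11**
Product: **12** (4E)‑7‑[(1S)‑2,2‑dimethyl‑6‑methylidenecyclohexyl]‑5‑methyl‑2‑[(1R,2R,4aS,8aS)‑2‑(TBSO)‑2,5,5,8a‑tetramethyldecahydronaphthalen‑1‑yl]hept‑4‑enoic acid
Conditions: LDA (2.5 equiv), THF, −78 °C; TMSCl (3 equiv), −78 → 50 °C; then 1 M HCl/THF, 0 °C
Reagents that add atoms: none (the TMS group is removed on work‑up)
Why: Ireland–Claisen [3,3] rearrangement of the silyl ketene acetal through a chair transition state forms the C11–C12 bond and the E‑trisubstituted alkene (the Z isomer is removed in Step 14). The new C11 stereocentre is transient and is removed in Step 13, and the existing centres are not touched.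

**Step 12**
Reactants: **12**
Product: **13** thiohydroxamate (Barton) ester
Conditions: (COCl)2, DMF (cat.), CH2Cl2; then sodium 2‑thioxopyridin‑1‑olate, DMAP (cat.), CH2Cl2, 0 °C, dark
Reagents that add atoms: sodium pyrithione, [Na+].[S-]c1cccc[n+]1[O-]
Why: Acylation of the N‑hydroxypyridinethione salt activates the acid as a radical precursor.

**Step 13**
Reactants: **13**
Product: **14** TBS ether of ambrein
Conditions: t‑BuSH (10 equiv), hν (tungsten lamp), THF, 10 → 25 °C
Reagents that add atoms: none (the H comes from t‑BuSH)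
Why: Barton radical decarboxylation replaces the carboxyl group by H, which removes the transient C11 stereocentre and the linker carbon.

**Step 14**
Reactants: **14**
Product: **15** ambrein
Conditions: TBAF (5 equiv), THF, 65 °C; then AgNO3–SiO2 chromatography to remove the Z isomer
Reagents that add atoms: none
Why: Fluoride cleaves the tertiary silyl ether to give the free 8α‑alcohol, and the E/Z isomers are separated at this stage.

## Compound list
1 | (+)-sclareolide | O=C1C[C@@H]2[C@@]3(C)CCCC(C)(C)[C@@H]3CC[C@@]2(C)O1 | starting material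
2 | (1R,2R,4aS,8aS)-1-(2-hydroxyethyl)-2,5,5,8a-tetramethyldecahydronaphthalen-2-ol (ambradiol) | OCC[C@@H]1[C@@]2(C)CCCC(C)(C)[C@@H]2CC[C@@]1(C)O | intermediate
3 | 2-[(1R,2R,4aS,8aS)-2-hydroxy-2,5,5,8a-tetramethyldecahydronaphthalen-1-yl]ethyl pivalate | CC(C)(C)C(=O)OCC[C@@H]1[C@@]2(C)CCCC(C)(C)[C@@H]2CC[C@@]1(C)O | intermediate
4 | 2-[(1R,4aS,8aS)-2-hydroperoxy-2,5,5,8a-tetramethyldecahydronaphthalen-1-yl]ethyl pivalate (C2 epimers) | CC(C)(C)C(=O)OCC[C@@H]1[C@@]2(C)CCCC(C)(C)[C@@H]2CCC1(C)OO | intermediate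
5 | (3R)-3-hydroxy-3-[(1S,2S)-1,3,3-trimethyl-2-(3-oxobutyl)cyclohexyl]propyl pivalate | CC(=O)CC[C@H]1C(C)(C)CCC[C@]1(C)[C@H](O)CCOC(=O)C(C)(C)C | intermediate
6 | (S)-4-(2,2-dimethyl-6-methylenecyclohexyl)butan-2-one | CC(=O)CC[C@H]1C(C)(C)CCCC1=C | intermediate
7 | (3RS)-5-[(1S)-2,2-dimethyl-6-methylenecyclohexyl]-3-methylpent-1-en-3-ol | C=CC(C)(O)CC[C@H]1C(C)(C)CCCC1=C | intermediate
8 | (1R,2R,4aS,8aS)-2-(TBSO)-1-[2-(TBSO)ethyl]-2,5,5,8a-tetramethyldecahydronaphthalene | CC(C)(C)[Si](C)(C)OCC[C@@H]1[C@@]2(C)CCCC(C)(C)[C@@H]2CC[C@@]1(C)O[Si](C)(C)C(C)(C)C | intermediate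
9 | 2-[(1R,2R,4aS,8aS)-2-(TBSO)-2,5,5,8a-tetramethyldecahydronaphthalen-1-yl]ethanol | OCC[C@@H]1[C@@]2(C)CCCC(C)(C)[C@@H]2CC[C@@]1(C)O[Si](C)(C)C(C)(C)C | intermediate
10 | 2-[(1R,2R,4aS,8aS)-2-(TBSO)-2,5,5,8a-tetramethyldecahydronaphthalen-1-yl]acetic acid | OC(=O)C[C@@H]1[C@@]2(C)CCCC(C)(C)[C@@H]2CC[C@@]1(C)O[Si](C)(C)C(C)(C)C | intermediate
11 | 5-[(1S)-2,2-dimethyl-6-methylidenecyclohexyl]-3-methylpent-1-en-3-yl ester of acid **10** | C=CC(C)(CC[C@H]1C(C)(C)CCCC1=C)OC(=O)C[C@@H]1[C@@]2(C)CCCC(C)(C)[C@@H]2CC[C@@]1(C)O[Si](C)(C)C(C)(C)C | intermediate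
12 | (4E)-7-[(1S)-2,2-dimethyl-6-methylidenecyclohexyl]-5-methyl-2-[(1R,2R,4aS,8aS)-2-(TBSO)-2,5,5,8a-tetramethyldecahydronaphthalen-1-yl]hept-4-enoic acid (C2 epimeric) | C=C1CCCC(C)(C)[C@@H]1CC/C(C)=C/CC(C(=O)O)[C@@H]1[C@@]2(C)CCCC(C)(C)[C@@H]2CC[C@@]1(C)O[Si](C)(C)C(C)(C)C | intermediate
13 | 2-thioxopyridin-1(2H)-yl ester of acid **12** | C=C1CCCC(C)(C)[C@@H]1CC/C(C)=C/CC(C(=O)ON1C=CC=CC1=S)[C@@H]1[C@@]2(C)CCCC(C)(C)[C@@H]2CC[C@@]1(C)O[Si](C)(C)C(C)(C)C | intermediate
14 | TBS ether of ambrein | C=C1CCCC(C)(C)[C@@H]1CC/C(C)=C/CC[C@@H]1[C@@]2(C)CCCC(C)(C)[C@@H]2CC[C@@]1(C)O[Si](C)(C)C(C)(C)C | intermediate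
15 | ambrein, (1R,2R,4aS,8aS)-1-{(3E)-6-[(1S)-2,2-dimethyl-6-methylidenecyclohexyl]-4-methylhex-3-en-1-yl}-2,5,5,8a-tetramethyldecahydronaphthalen-2-ol | C=C1CCCC(C)(C)[C@@H]1CC/C(C)=C/CC[C@@H]1[C@@]2(C)CCCC(C)(C)[C@@H]2CC[C@@]1(C)O | target

## Summary
Total steps: 14.
Longest linear sequence: 11 steps (1 → 2 → 3 → 4 → 5 → 6 → 7 → 11 → 12 → 13 → 14 → 15 in the compound numbering).

Three steps most likely to fail:
1. **Step 4 (Hock/Criegee ring‑B opening)**. Competing elimination, or migration of C7 instead of C9, would lower the yield. Fallback: dehydrate the C8 alcohol to the Δ8(9) alkene, ozonolyse to the C8/C9 diketone, and carry out a Baeyer–Villiger at C9 to reach the same ring‑A fragment by a different route.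
2. **Step 5 (regioselective exocyclic alkene)**. Pb(IV) may acetoxylate the methyl ketone, or the radical may eliminate toward C1 or C5, giving endocyclic alkenes. Fallback: oxidise C9‑OH to the ketone, Baeyer–Villiger to the tertiary C10 ester, hydrolyse to the tertiary alcohol, and use a Hofmann‑selective cobaloxime/photoredox dehydration.
3. **Step 11 (Ireland–Claisen)**. The tertiary allylic ester may ionise, and E:Z selectivity is modest because Me and CH2CH2R are sterically similar. Fallback: switch to a secondary 2‑methylallylic alcohol (C13 carbinol on the bicyclic side) with the monocyclic acetic acid, which gives E‑alkene selectively through a chair transition state, or make the alkene by Julia–Kocienski olefination instead.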